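**Retrosynthetic overview**

1. The strategy rests on ring A, a fully substituted benzene: C5–OH and C8–OMe are para, C6–OMe and C7–OMe sit between them, and C4a/C8a carry C4 and O1. This is the substitution map of a hydroquinone monoether grown from a squaric ester.
2. Ring A is opened at C5–C4a (6π closure of a dienylketene) back to cyclobutenone 12. Compound 12 is cut at C8–C8a into dimethyl squarate 9 and the 6-lithiated 2-aryl-dihydropyran 10.
3. Ring C (the pyran) comes from a hetero-Diels–Alder reaction of the ring B aldehyde 3 with Danishefsky's diene 4. Ring B is bought as 3,4-dihydroxybenzaldehyde and masked as its diphenylmethylene ketal.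
4. Ring order: ring B (purchased), ring C (step 2), ring A (step 6). The endgame is C5–O benzylation, C4 oxidation, C2–C3 dehydrogenation and one hydrogenolysis.

Key step: step 6

Assumption: the target is achiral, so intermediates 5–18 are racemic and the 2,4-cis relationship drawn (from step 3) is erased in steps 9 and 10. O4 carries triisopropylsilyl because t-BuLi metalates Si–CH3 groups, and the C5 phenol is benzylated after the key step because a free, fully oxygenated hydroquinone monoether would not survive the C4 oxidation.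

**Route**

Step 1
Reactants: 1 3,4-dihydroxybenzaldehyde; 2 dichlorodiphenylmethane
Product: 3 2,2-diphenyl-1,3-benzodioxole-5-carbaldehyde
Conditions: Ph2O, 175 °C, N2 stream
Reagents that add atoms: none
Why: Ketalization of the catechol by double substitution on the gem-dichloride gives the diphenylmethylene ketal, which is inert to the organolithium, hydride, fluoride and oxidants used later and is removed by hydrogenolysis at the end.

Step 2
Reactants: 3 2,2-diphenyl-1,3-benzodioxole-5-carbaldehyde; 4 (E)-1-methoxy-3-(trimethylsilyloxy)buta-1,3-diene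
Product: 6 2-(2,2-diphenyl-1,3-benzodioxol-5-yl)-2,3-dihydro-4H-pyran-4-one (racemic), via cycloadduct 5 (not isolated)
Conditions: ZnCl2 (1 equiv), THF, rt; then CF3CO2H (cat.), CH2Cl2, 0 °C
Reagents that add atoms: none
Why: The Lewis acid-promoted hetero-Diels–Alder reaction (Danishefsky cyclocondensation) of the aldehyde gives cycloadduct 5, and brief acid treatment cleaves the silyl enol ether and eliminates methanol to the vinylogous ester; C2 is formed racemic and is removed in step 10.

Step 3
Reactants: 6 2-(2,2-diphenyl-1,3-benzodioxol-5-yl)-2,3-dihydro-4H-pyran-4-one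
Product: 7 (2R*,4R*)-2-(2,2-diphenyl-1,3-benzodioxol-5-yl)-3,4-dihydro-2H-pyran-4-ol (2,4-cis, racemic)
Conditions: NaBH4, CeCl3·7H2O, MeOH, −78 → 0 °C
Reagents that add atoms: none
Why: Luche reduction gives clean 1,2-reduction of the enone, and axial hydride delivery should place the hydroxyl mainly cis to the equatorial C2 aryl group (substrate control); the configuration is of no consequence because C4 returns to a ketone in step 9.

Step 4
Reactants: 7 (2R*,4R*)-2-(2,2-diphenyl-1,3-benzodioxol-5-yl)-3,4-dihydro-2H-pyran-4-ol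
Product: 8 (2R*,4R*)-2-(2,2-diphenyl-1,3-benzodioxol-5-yl)-4-(triisopropylsilyloxy)-3,4-dihydro-2H-pyran
Conditions: TIPSCl, imidazole, DMF, rt
Reagents that add atoms: chlorotriisopropylsilane, CC(C)[Si](Cl)(C(C)C)C(C)C
Why: Silyl ether formation under basic conditions spares the acid-sensitive enol ether, and the triisopropylsilyl group has no Si–CH3 hydrogen for t-BuLi to remove in step 5.

Step 5
Reactants: 8 (2R*,4R*)-2-(2,2-diphenyl-1,3-benzodioxol-5-yl)-4-(triisopropylsilyloxy)-3,4-dihydro-2H-pyran; 9 dimethyl squarate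
Product: 12 4-[(2R*,4R*)-2-(2,2-diphenyl-1,3-benzodioxol-5-yl)-4-(triisopropylsilyloxy)-3,4-dihydro-2H-pyran-6-yl]-2,3,4-trimethoxycyclobut-2-en-1-one (two diastereomers at the cyclobutenone carbon), via 6-lithio dihydropyran 10 (not isolated), via lithium alkoxide 11 (not isolated)
Conditions: t-BuLi (1.5 equiv), THF, −78 → 0 °C; cannulate into 9, THF, −78 °C; MeOTf, −78 → 0 °C
Reagents that add atoms: methyl trifluoromethanesulfonate, COS(=O)(=O)C(F)(F)F
Why: α-Lithiation of the cyclic enol ether at the vinylic C6–H (the reaction used for C1-lithiation of silylated glycals, favoured over the tertiary benzylic C2–H by sp2 acidity and O1 coordination), 1,2-addition of the vinyllithium to one squarate carbonyl and O-methylation of the tertiary lithium alkoxide in the same flask give 12; the new quaternary centre is formed without control and is planarised in step 6.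

Step 6
Reactants: 12 4-[(2R*,4R*)-2-(2,2-diphenyl-1,3-benzodioxol-5-yl)-4-(triisopropylsilyloxy)-3,4-dihydro-2H-pyran-6-yl]-2,3,4-trimethoxycyclobut-2-en-1-one
Product: 15 (2R*,4R*)-2-(2,2-diphenyl-1,3-benzodioxol-5-yl)-6,7,8-trimethoxy-4-(triisopropylsilyloxy)chroman-5-ol (2,4-cis, racemic), via dienylketene 13 (not isolated), via cyclohexadienone 14 (not isolated)
Conditions: PhMe (degassed), 110 °C, Ar
Reagents that add atoms: none
Why: Heating breaks the bond between the carbonyl carbon and the sp3 carbon of the cyclobutenone in a thermal conrotatory 4π ring opening to dienylketene 13, a disrotatory 6π electrocyclization then joins the ketene carbon to C5 of the dihydropyran (the future C5–C4a bond) to give cyclohexadienone 14, and enolization of its C4a–H gives phenol 15. This is the Moore rearrangement of 4-alkenyl-4-alkoxycyclobutenones to hydroquinone monoethers, whose closest relatives are the squarate adducts of 2-lithiated cyclic enol ethers. Ring A is the ring closed, by the 6π electrocyclization, and no lasting stereocentre is made because C4a is sp3 only in 14, while C2 and C4 are untouched. The step needs the alkenyl group and not the methoxy group to turn inward toward the ketene, and the donor methoxy group on the sp3 carbon rotates outward by torquoselectivity, which secures that geometry. The oxygen pattern follows from connectivity: the ketene oxygen becomes the free C5–OH, the two vinylic methoxy groups become C6–OMe and C7–OMe, and the quaternary methoxy carbon becomes C8 next to O1. Degassed, nucleophile-free toluene keeps the ketene from being trapped and the electron-rich phenol from air oxidation, and 110 °C should be too low for the ortho-hydroxybenzylic silyl ether to lose silanol.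

Step 7
Reactants: 15 (2R*,4R*)-2-(2,2-diphenyl-1,3-benzodioxol-5-yl)-6,7,8-trimethoxy-4-(triisopropylsilyloxy)chroman-5-ol
Product: 16 (2R*,4R*)-5-(benzyloxy)-2-(2,2-diphenyl-1,3-benzodioxol-5-yl)-6,7,8-trimethoxy-4-(triisopropylsilyloxy)chroman
Conditions: BnBr, K2CO3, DMF, rt, Ar
Reagents that add atoms: benzyl bromide, BrCc1ccccc1
Why: Williamson etherification of the phenol masks the oxidation-prone hydroquinone monoether before C4 is oxidised; the silyl ether and the ketal are stable to K2CO3, and the ring has no free carbon for C-alkylation.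

Step 8
Reactants: 16 (2R*,4R*)-5-(benzyloxy)-2-(2,2-diphenyl-1,3-benzodioxol-5-yl)-6,7,8-trimethoxy-4-(triisopropylsilyloxy)chroman
Product: 17 (2R*,4R*)-5-(benzyloxy)-2-(2,2-diphenyl-1,3-benzodioxol-5-yl)-6,7,8-trimethoxychroman-4-ol
Conditions: Bu4NF, THF, 0 °C → rt
Reagents that add atoms: none
Why: Fluoride-mediated desilylation frees the benzylic alcohol under non-acidic conditions, which avoids ionisation of the electron-rich flavan-4-ol.

Step 9
Reactants: 17 (2R*,4R*)-5-(benzyloxy)-2-(2,2-diphenyl-1,3-benzodioxol-5-yl)-6,7,8-trimethoxychroman-4-ol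
Product: 18 5-(benzyloxy)-2-(2,2-diphenyl-1,3-benzodioxol-5-yl)-6,7,8-trimethoxychroman-4-one (racemic)
Conditions: Dess–Martin periodinane, NaHCO3, CH2Cl2, 0 °C → rt
Reagents that add atoms: none
Why: Buffered Dess–Martin oxidation of the secondary benzylic alcohol gives the flavanone and removes the C4 stereocentre; with the phenol benzylated the pentaoxygenated ring offers no site for oxidation.

Step 10
Reactants: 18 5-(benzyloxy)-2-(2,2-diphenyl-1,3-benzodioxol-5-yl)-6,7,8-trimethoxychroman-4-one
Product: 19 5-(benzyloxy)-2-(2,2-diphenyl-1,3-benzodioxol-5-yl)-6,7,8-trimethoxy-4H-chromen-4-one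
Conditions: I2 (10 mol %), DMSO, 130 °C
Reagents that add atoms: none
Why: Iodine-catalysed dehydrogenation of a flavanone to a flavone (α-iodination through the enol, loss of HI, reoxidation of HI by DMSO) removes the last stereocentre at C2; ring A has no free position for iodination.

Step 11
Reactants: 19 5-(benzyloxy)-2-(2,2-diphenyl-1,3-benzodioxol-5-yl)-6,7,8-trimethoxy-4H-chromen-4-one
Product: 20 sideritiflavone, 2-(3,4-dihydroxyphenyl)-5-hydroxy-6,7,8-trimethoxy-4H-chromen-4-one
Conditions: H2 (1 atm), 10% Pd/C, THF/MeOH, rt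
Reagents that add atoms: none
Why: Catalytic hydrogenolysis cleaves the benzyl ether and both benzylic C–O bonds of the diphenylmethylene ketal in one operation, under conditions at which the C2=C3 bond of the flavone (a vinylogous ester) should not be reduced.

**Compound list**

1 | 3,4-dihydroxybenzaldehyde | O=Cc1ccc(O)c(O)c1 | starting material
2 | dichlorodiphenylmethane | ClC(Cl)(c1ccccc1)c1ccccc1 | starting material
3 | 2,2-diphenyl-1,3-benzodioxole-5-carbaldehyde | O=Cc1ccc2OC(c3ccccc3)(c3ccccc3)Oc2c1 | intermediate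
4 | (E)-1-methoxy-3-(trimethylsilyloxy)buta-1,3-diene | CO/C=C/C(=C)O[Si](C)(C)C | starting material
5 | 2-(2,2-diphenyl-1,3-benzodioxol-5-yl)-6-methoxy-4-(trimethylsilyloxy)-3,6-dihydro-2H-pyran (racemic, mixture at C6) | COC1C=C(O[Si](C)(C)C)CC(c2ccc3OC(c4ccccc4)(c4ccccc4)Oc3c2)O1 | intermediate (not isolated)
6 | 2-(2,2-diphenyl-1,3-benzodioxol-5-yl)-2,3-dihydro-4H-pyran-4-one (racemic) | O=C1C=COC(c2ccc3OC(c4ccccc4)(c4ccccc4)Oc3c2)C1 | intermediate
7 | (2R*,4R*)-2-(2,2-diphenyl-1,3-benzodioxol-5-yl)-3,4-dihydro-2H-pyran-4-ol (2,4-cis, racemic; one enantiomer drawn) | O[C@H]1C=CO[C@@H](c2ccc3OC(c4ccccc4)(c4ccccc4)Oc3c2)C1 | intermediate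
8 | (2R*,4R*)-2-(2,2-diphenyl-1,3-benzodioxol-5-yl)-4-(triisopropylsilyloxy)-3,4-dihydro-2H-pyran (racemic; one enantiomer drawn) | CC(C)[Si](O[C@H]1C=CO[C@@H](c2ccc3OC(c4ccccc4)(c4ccccc4)Oc3c2)C1)(C(C)C)C(C)C | intermediate
9 | dimethyl squarate (3,4-dimethoxycyclobut-3-ene-1,2-dione) | COC1=C(OC)C(=O)C1=O | starting material
10 | 6-lithio derivative of 8 | CC(C)[Si](O[C@H]1C=C([Li])O[C@@H](c2ccc3OC(c4ccccc4)(c4ccccc4)Oc3c2)C1)(C(C)C)C(C)C | intermediate (not isolated)
11 | lithium alkoxide of the 4-hydroxy-2,3-dimethoxy-4-(dihydropyran-6-yl)cyclobutenone adduct | CC(C)[Si](O[C@H]1C=C(C2(O[Li])C(OC)=C(OC)C2=O)O[C@@H](c3ccc4OC(c5ccccc5)(c5ccccc5)Oc4c3)C1)(C(C)C)C(C)C | intermediate (not isolated)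
12 | 4-[(2R*,4R*)-2-(2,2-diphenyl-1,3-benzodioxol-5-yl)-4-(triisopropylsilyloxy)-3,4-dihydro-2H-pyran-6-yl]-2,3,4-trimethoxycyclobut-2-en-1-one (racemic, two diastereomers at the cyclobutenone carbon) | CC(C)[Si](O[C@H]1C=C(C2(OC)C(OC)=C(OC)C2=O)O[C@@H](c3ccc4OC(c5ccccc5)(c5ccccc5)Oc4c3)C1)(C(C)C)C(C)C | intermediate
13 | dienylketene from ring opening of 12 (pyranyl cis to the ketenyl group) | CC(C)[Si](O[C@H]1C=C(/C(OC)=C(OC)\C(OC)=C=O)O[C@@H](c2ccc3OC(c4ccccc4)(c4ccccc4)Oc3c2)C1)(C(C)C)C(C)C | intermediate (not isolated)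
14 | 4a-H cyclohexa-2,4-dienone tautomer of 15 (C4a configuration undefined) | CC(C)[Si](O[C@H]1C2C(=O)C(OC)=C(OC)C(OC)=C2O[C@@H](c3ccc4OC(c5ccccc5)(c5ccccc5)Oc4c3)C1)(C(C)C)C(C)C | intermediate (not isolated)
15 | (2R*,4R*)-2-(2,2-diphenyl-1,3-benzodioxol-5-yl)-6,7,8-trimethoxy-4-(triisopropylsilyloxy)chroman-5-ol (racemic; one enantiomer drawn) | CC(C)[Si](O[C@H]1c2c(O)c(OC)c(OC)c(OC)c2O[C@@H](c3ccc4OC(c5ccccc5)(c5ccccc5)Oc4c3)C1)(C(C)C)C(C)C | intermediate
16 | (2R*,4R*)-5-(benzyloxy)-2-(2,2-diphenyl-1,3-benzodioxol-5-yl)-6,7,8-trimethoxy-4-(triisopropylsilyloxy)chroman (racemic) | CC(C)[Si](O[C@H]1c2c(OCc6ccccc6)c(OC)c(OC)c(OC)c2O[C@@H](c3ccc4OC(c5ccccc5)(c5ccccc5)Oc4c3)C1)(C(C)C)C(C)C | intermediate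
17 | (2R*,4R*)-5-(benzyloxy)-2-(2,2-diphenyl-1,3-benzodioxol-5-yl)-6,7,8-trimethoxychroman-4-ol (racemic) | O[C@H]1c2c(OCc6ccccc6)c(OC)c(OC)c(OC)c2O[C@@H](c3ccc4OC(c5ccccc5)(c5ccccc5)Oc4c3)C1 | intermediate
18 | 5-(benzyloxy)-2-(2,2-diphenyl-1,3-benzodioxol-5-yl)-6,7,8-trimethoxychroman-4-one (racemic) | COc1c(OC)c(OCc6ccccc6)c2C(=O)CC(c3ccc4OC(c5ccccc5)(c5ccccc5)Oc4c3)Oc2c1OC | intermediate
19 | 5-(benzyloxy)-2-(2,2-diphenyl-1,3-benzodioxol-5-yl)-6,7,8-trimethoxy-4H-chromen-4-one | COc1c(OC)c(OCc6ccccc6)c2c(=O)cc(-c3ccc4OC(c5ccccc5)(c5ccccc5)Oc4c3)oc2c1OC | intermediate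
20 | sideritiflavone, 2-(3,4-dihydroxyphenyl)-5-hydroxy-6,7,8-trimethoxy-4H-chromen-4-one | COc1c(OC)c(O)c2c(=O)cc(-c3ccc(O)c(O)c3)oc2c1OC | target

**Step count**

Total steps: 11. Longest linear sequence: 11 steps (from 1; dimethyl squarate 9 enters at step 5).

**Steps most likely to fail**

Step 5. Deprotonation may not be selective for the vinylic C6–H: metalation of the benzodioxole ring ortho to oxygen or of the benzylic C2–H, or incomplete lithiation, would give mixtures of squarate adducts. The fallback makes the C6 anion by tin–lithium exchange, so its position is fixed by an earlier bond. It sets out from 8. Hydration of the enol ether (Ph3P·HBr cat., H2O, THF) should give the 2-hydroxytetrahydropyran (lactol) F1. Oxidation with Ag2CO3 on Celite (PhMe, 80 °C) gives the δ-lactone F2. KN(SiMe3)2 added to the lactone and (PhO)2P(O)Cl (THF/HMPA, −78 °C, so the enolate is trapped before β-elimination) gives the ketene acetal phosphate F3. Pd(PPh3)4, Me3SnSnMe3 and LiCl (THF, 65 °C) convert it into the 6-trimethylstannyl dihydropyran F4. MeLi (THF, −78 °C) then delivers 10, where the fallback rejoins the route (addition to 9 and MeOTf quench as in step 5).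

Step 6. The ketene may be diverted before it cyclises (trapping by adventitious nucleophiles, oligomerisation), or the product may lose silanol through an ortho-quinone methide at the reaction temperature or be air-oxidised. The fallback gives up the ring expansion and uses a preformed ring A. It sets out from 3. Claisen–Schmidt condensation with commercially listed 2'-hydroxy-3',4',5',6'-tetramethoxyacetophenone (CC(=O)c1c(O)c(OC)c(OC)c(OC)c1OC; KOH, EtOH, rt) should give the 2'-hydroxychalcone F5. Oxidative cyclisation with I2 (cat.) in DMSO at 130 °C gives the 5,6,7,8-tetramethoxyflavone ketal F6. Aqueous HCl in EtOH at reflux hydrolyses the ketal and, assisted by the peri carbonyl, cleaves only the C5 methyl ether, so the fallback comes back at 20. Any acid-induced ring opening and reclosure of the pyranone is degenerate for this substitution pattern.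

Step 11. Hydrogenolysis of the ketal may lag behind debenzylation, and prolonged exposure may saturate C2=C3. The fallback replaces hydrogenolysis by two acid-mediated cleavages. It sets out from 19. Hot AcOH/H2O (4:1, reflux) hydrolyses the ketal to 5-(benzyloxy)-2-(3,4-dihydroxyphenyl)-6,7,8-trimethoxy-4H-chromen-4-one F7. BCl3 (CH2Cl2, −78 °C) then removes the benzyl group selectively through chelation to the C4 carbonyl and gives 20.

**Further compounds**

F1 | step 5 | (4R*,6R*)-6-(2,2-diphenyl-1,3-benzodioxol-5-yl)-4-(triisopropylsilyloxy)tetrahydro-2H-pyran-2-ol (lactol, anomer mixture) | CC(C)[Si](O[C@H]1CC(O)O[C@@H](c2ccc3OC(c4ccccc4)(c4ccccc4)Oc3c2)C1)(C(C)C)C(C)C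
F2 | step 5 | (4R*,6R*)-6-(2,2-diphenyl-1,3-benzodioxol-5-yl)-4-(triisopropylsilyloxy)tetrahydro-2H-pyran-2-one | CC(C)[Si](O[C@H]1CC(=O)O[C@@H](c2ccc3OC(c4ccccc4)(c4ccccc4)Oc3c2)C1)(C(C)C)C(C)C
F3 | step 5 | (2R*,4R*)-2-(2,2-diphenyl-1,3-benzodioxol-5-yl)-4-(triisopropylsilyloxy)-3,4-dihydro-2H-pyran-6-yl diphenyl phosphate | CC(C)[Si](O[C@H]1C=C(OP(=O)(Oc2ccccc2)Oc2ccccc2)O[C@@H](c3ccc4OC(c5ccccc5)(c5ccccc5)Oc4c3)C1)(C(C)C)C(C)C
F4 | step 5 | (2R*,4R*)-2-(2,2-diphenyl-1,3-benzodioxol-5-yl)-4-(triisopropylsilyloxy)-6-(trimethylstannyl)-3,4-dihydro-2H-pyran | CC(C)[Si](O[C@H]1C=C([Sn](C)(C)C)O[C@@H](c2ccc3OC(c4ccccc4)(c4ccccc4)Oc3c2)C1)(C(C)C)C(C)C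
F5 | step 6 | (E)-3-(2,2-diphenyl-1,3-benzodioxol-5-yl)-1-(2-hydroxy-3,4,5,6-tetramethoxyphenyl)prop-2-en-1-one | COc1c(OC)c(OC)c(O)c(C(=O)/C=C/c2ccc3OC(c4ccccc4)(c4ccccc4)Oc3c2)c1OC
F6 | step 6 | 2-(2,2-diphenyl-1,3-benzodioxol-5-yl)-5,6,7,8-tetramethoxy-4H-chromen-4-one | COc1c(OC)c(OC)c2c(=O)cc(-c3ccc4OC(c5ccccc5)(c5ccccc5)Oc4c3)oc2c1OC
F7 | step 11 | 5-(benzyloxy)-2-(3,4-dihydroxyphenyl)-6,7,8-trimethoxy-4H-chromen-4-one | COc1c(OC)c(OCc2ccccc2)c2c(=O)cc(-c3ccc(O)c(O)c3)oc2c1OC
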